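**Retrosynthetic overview**
1. 19 ⇐ 16: the enone (C1=O, C2=C3) is installed last by a singlet-oxygen ene reaction on a C1=C2 cyclohexene. Because C6 is quaternary, only one regiochemical outcome is possible.
2. 16 ⇐ 12 + 14: the aryl ketone comes from a carboxylic acid and 3,4-dimethoxyphenyllithium.
3. Key step, 12 ⇐ 9: an Ireland–Claisen rearrangement makes the C6–C8 bond, the quaternary centre and the CHMe centre together. Chirality is transferred 1,3 from a sacrificial C2 carbinol, so no ketone enolate is allylated or alkylated.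
4. 9 ⇐ 5: allyl Grignard addition, oxidative 1,3-transposition, Luche reduction, acylation.
5. 5 ⇐ 1: monomethylation, lipase desymmetrisation and oxidation/elimination of a meso all-cis triol. No ring is formed: ring A (carbocycle) comes from 1 and ring B (arene) from 13.

Locants are those of the target throughout: C1 = ring C=O, C2=C3, C4 = CHOMe, C5 = CH2, C6 = quaternary carbon, C7 = aryl ketone carbon, C8 = CHMe.

Which carbinol of diol 2 a given lipase prefers is to be established on the first run.

**Step 1**
Reactants: 1 cis,cis-cyclohexane-1,3,5-triol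
Product: 2 (1R,3S,5s)-5-methoxycyclohexane-1,3-diol (all-cis; meso)
Conditions: NaH (1.0 equiv), MeI (1.0 equiv), DMF, 0 to 23 °C
Reagents that add atoms: iodomethane CI
Why: Williamson etherification with one equivalent of base and MeI gives the mono-ether statistically (unreacted 1 is recycled), touches no C–O stereocentre and leaves a meso compound whose mirror plane runs through the new CHOMe carbon.

**Step 2**
Reactants: 2 (1R,3S,5s)-5-methoxycyclohexane-1,3-diol
Product: 3 (1R,3R,5S)-3-hydroxy-5-methoxycyclohexyl acetate (all-cis)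
Conditions: lipase (immobilised) chosen from a panel for the (1R,3R,5S) acetate, vinyl acetate, t-BuOMe, 30 °C
Reagents that add atoms: vinyl acetate C=COC(C)=O
Why: Lipase-catalysed desymmetrisation by irreversible transesterification acylates only the (R)-configured of the two enantiotopic carbinols, which fixes the absolute configuration of the CHOMe carbon (C4 of the target) without the 50 % ceiling of a resolution.

**Step 3**
Reactants: 3 (1R,3R,5S)-3-hydroxy-5-methoxycyclohexyl acetate
Product: 5 (5R)-5-methoxycyclohex-2-en-1-one, via keto acetate 4 (not isolated)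
Conditions: 2,2,6,6-tetramethylpiperidine-1-oxyl (cat.), KBr (cat.), NaOCl, NaHCO3, CH2Cl2/H2O, 0 °C; organic layer, then 1,8-diazabicyclo[5.4.0]undec-7-ene, 0 °C
Reagents that add atoms: none
Why: Anelli oxidation of the free carbinol followed by E1cB loss of the better leaving group (acetate, not methoxide) gives the enone, and since step 2 told the oxidised and the eliminated carbinol apart, the remaining stereocentre is (R).

**Step 4**
Reactants: 5 (5R)-5-methoxycyclohex-2-en-1-one
Product: 6 (5R)-5-methoxy-1-(prop-2-en-1-yl)cyclohex-2-en-1-ol (both C1 epimers)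
Conditions: CH2=CHCH2MgBr, THF, −78 °C; H2O
Reagents that add atoms: allylmagnesium bromide C=CC[Mg]Br
Why: Grignard 1,2-addition works because allyl Grignard reagents attack the enone carbonyl far faster than they deprotonate or add 1,4, and the new carbinol centre (the future C6) is a mixture that step 5 erases.

**Step 5**
Reactants: 6 (5R)-5-methoxy-1-(prop-2-en-1-yl)cyclohex-2-en-1-ol
Product: 7 (5S)-5-methoxy-3-(prop-2-en-1-yl)cyclohex-2-en-1-one
Conditions: [C5H5NH][CrO3Cl], 4 Å molecular sieves, CH2Cl2, 23 °C
Reagents that add atoms: pyridinium chlorochromate [O-][Cr](=O)(=O)Cl.c1cc[nH+]cc1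
Why: In the Babler–Dauben oxidative transposition the hexavalent chromium ester of the tertiary allylic alcohol undergoes a [3,3] shift and the secondary chromate collapses to the β-allyl enone, with the CHOMe centre untouched (its descriptor changes to S only through the CIP priorities).

**Step 6**
Reactants: 7 (5S)-5-methoxy-3-(prop-2-en-1-yl)cyclohex-2-en-1-one
Product: 8 (1S,5S)-5-methoxy-3-(prop-2-en-1-yl)cyclohex-2-en-1-ol (OH cis to OMe)
Conditions: NaBH4, CeCl3·7H2O, MeOH, −78 °C
Reagents that add atoms: none
Why: Luche 1,2-reduction delivers hydride axially to the half-chair with the 5-methoxy group pseudo-equatorial (as in carvone to cis-carveol), so the sacrificial C2 carbinol is set on the same face as the methoxy group.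

**Step 7**
Reactants: 8 (1S,5S)-5-methoxy-3-(prop-2-en-1-yl)cyclohex-2-en-1-ol
Product: 9 (1S,5S)-5-methoxy-3-(prop-2-en-1-yl)cyclohex-2-en-1-yl propanoate
Conditions: (EtCO)2O, Et3N, 4-(dimethylamino)pyridine (cat.), CH2Cl2, 0 °C
Reagents that add atoms: propionic anhydride CCC(=O)OC(=O)CC
Why: Nucleophile-catalysed O-acylation of the secondary allylic alcohol retains configuration because the carbinol C–O bond is not touched.

**Step 8 (key step)**
Reactants: 9 (1S,5S)-5-methoxy-3-(prop-2-en-1-yl)cyclohex-2-en-1-yl propanoate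
Product: 12 (2R)-2-[(1R,5R)-5-methoxy-1-(prop-2-en-1-yl)cyclohex-2-en-1-yl]propanoic acid, via Z silyl ketene acetal 10 (not isolated), via silyl ester 11 (not isolated)
Conditions: LiN(iPr)2, THF/DMPU 2:1, −78 °C; t-BuMe2SiCl; to 23 °C, then 60 °C; 1 M HCl
Reagents that add atoms: none
Why: In this Ireland–Claisen rearrangement LiN(iPr)2 in THF/DMPU gives the Z silyl ketene acetal (methyl cis to OSi), the suprafacial [3,3] shift forms the C6–C8 bond on the face that carried the C2–O bond (cis to OMe, allyl pushed to the other face, the C6 configuration of the target), and because a boat array would need the half-chair in which the cis-methoxy group is axial and syn to both reacting termini, the chair array (ring in a boat-like form, OMe equatorial) is expected, which with the Z acetal places the C8 methyl as in the target (8R).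

**Step 9**
Reactants: 12 (2R)-2-[(1R,5R)-5-methoxy-1-(prop-2-en-1-yl)cyclohex-2-en-1-yl]propanoic acid; 13 4-bromo-1,2-dimethoxybenzene
Product: 16 (2R)-1-(3,4-dimethoxyphenyl)-2-[(1R,5R)-5-methoxy-1-(prop-2-en-1-yl)cyclohex-2-en-1-yl]propan-1-one, via aryllithium 14 (not isolated), via dilithium gem-diolate 15 (not isolated)
Conditions: 13 (2.3 equiv), n-BuLi (2.2 equiv), THF, −78 °C; add 12, −78 to 23 °C; H2O
Reagents that add atoms: none
Why: In this organolithium addition to a lithium carboxylate (Gilman–Van Ess ketone synthesis) bromine–lithium exchange gives 14, the first equivalent deprotonates 12 and the second adds to give 15, which cannot collapse before the quench, so no tertiary alcohol forms and C8 is never alpha to a free ketone under basic conditions.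

**Step 10**
Reactants: 16 (2R)-1-(3,4-dimethoxyphenyl)-2-[(1R,5R)-5-methoxy-1-(prop-2-en-1-yl)cyclohex-2-en-1-yl]propan-1-one
Product: 19 (4S,6S)-6-[(2R)-1-(3,4-dimethoxyphenyl)-1-oxopropan-2-yl]-4-methoxy-6-(prop-2-en-1-yl)cyclohex-2-en-1-one, via allylic hydroperoxide 17 (not isolated), via allylic peracetate 18 (not isolated)
Conditions: O2, 5,10,15,20-tetraphenylporphyrin (cat.), visible light (>450 nm), Ac2O, pyridine, 4-(dimethylamino)pyridine (cat.), CH2Cl2, 0 °C
Reagents that add atoms: dioxygen O=O
Why: In this Schenck ene reaction followed by Kornblum–DeLaMare-type fragmentation singlet oxygen attacks only the ring cis-alkene (the monosubstituted allyl alkene and the acyl-deactivated arene are far slower), the only allylic hydrogens sit on C3 because C6 is quaternary so oxygen must end on C1 with the double bond moving to C2=C3, and in situ acetylation with base-induced loss of acetic acid gives the enone without touching C4, C6 or C8.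

**Compound list**
1 | cis,cis-cyclohexane-1,3,5-triol | O[C@H]1C[C@@H](O)C[C@@H](O)C1 | starting material
2 | (1R,3S,5s)-5-methoxycyclohexane-1,3-diol (all-cis, meso) | CO[C@H]1C[C@@H](O)C[C@@H](O)C1 | intermediate
3 | (1R,3R,5S)-3-hydroxy-5-methoxycyclohexyl acetate | CO[C@H]1C[C@@H](O)C[C@@H](OC(C)=O)C1 | intermediate
4 | (1S,3R)-3-methoxy-5-oxocyclohexyl acetate (keto acetate, not isolated) | CO[C@H]1CC(=O)C[C@@H](OC(C)=O)C1 | intermediate
5 | (5R)-5-methoxycyclohex-2-en-1-one | O=C1C=CC[C@@H](OC)C1 | intermediate
6 | (5R)-5-methoxy-1-(prop-2-en-1-yl)cyclohex-2-en-1-ol, both carbinol epimers | C=CCC1(O)C=CC[C@@H](OC)C1 | intermediate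
7 | (5S)-5-methoxy-3-(prop-2-en-1-yl)cyclohex-2-en-1-one | C=CCC1=CC(=O)C[C@@H](OC)C1 | intermediate
8 | (1S,5S)-5-methoxy-3-(prop-2-en-1-yl)cyclohex-2-en-1-ol (cis) | C=CCC1=C[C@@H](O)C[C@@H](OC)C1 | intermediate
9 | (1S,5S)-5-methoxy-3-(prop-2-en-1-yl)cyclohex-2-en-1-yl propanoate | C=CCC1=C[C@@H](OC(=O)CC)C[C@@H](OC)C1 | intermediate
10 | Z tert-butyldimethylsilyl ketene acetal of 9 (methyl cis to OSi, not isolated) | C/C=C(\O[Si](C)(C)C(C)(C)C)O[C@@H]1C=C(CC=C)C[C@H](OC)C1 | intermediate
11 | tert-butyldimethylsilyl ester of 12 (not isolated) | C=CC[C@@]1([C@@H](C)C(=O)O[Si](C)(C)C(C)(C)C)C[C@H](OC)CC=C1 | intermediate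
12 | (2R)-2-[(1R,5R)-5-methoxy-1-(prop-2-en-1-yl)cyclohex-2-en-1-yl]propanoic acid | C=CC[C@@]1([C@@H](C)C(=O)O)C[C@H](OC)CC=C1 | intermediate
13 | 4-bromo-1,2-dimethoxybenzene | COc1ccc(Br)cc1OC | starting material
14 | 3,4-dimethoxyphenyllithium (not isolated) | [Li]c1ccc(OC)c(OC)c1 | intermediate
15 | dilithium gem-diolate from 12 and 14 (not isolated) | [Li+].[Li+].C=CC[C@@]1([C@@H](C)C([O-])([O-])c2ccc(OC)c(OC)c2)C[C@H](OC)CC=C1 | intermediate
16 | (2R)-1-(3,4-dimethoxyphenyl)-2-[(1R,5R)-5-methoxy-1-(prop-2-en-1-yl)cyclohex-2-en-1-yl]propan-1-one | C=CC[C@@]1([C@@H](C)C(=O)c2ccc(OC)c(OC)c2)C[C@H](OC)CC=C1 | intermediate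
17 | C1 allylic hydroperoxide of 16 with C2=C3 (configuration at C1 of no consequence, not isolated) | C=CC[C@@]1([C@@H](C)C(=O)c2ccc(OC)c(OC)c2)C[C@H](OC)C=CC1OO | intermediate
18 | C1 allylic peracetate (not isolated) | C=CC[C@@]1([C@@H](C)C(=O)c2ccc(OC)c(OC)c2)C[C@H](OC)C=CC1OOC(C)=O | intermediate
19 | (4S,6S)-6-[(2R)-1-(3,4-dimethoxyphenyl)-1-oxopropan-2-yl]-4-methoxy-6-(prop-2-en-1-yl)cyclohex-2-en-1-one | C=CC[C@@]1([C@@H](C)C(=O)c2ccc(OC)c(OC)c2)C[C@H](OC)C=CC1=O | target

**Totals**
Total steps: 10. Longest linear sequence: 10 (1 to 19). Compound 13 is bought and enters in step 9.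

**The three steps most likely to fail**

Step 8 (Ireland–Claisen: chair versus boat selectivity at C8, and a crowded all-cis transition state). The fallback sets out from 8 and comes back at 12.
- It separates the two stereocentres. Heating 8 with triethyl orthoacetate and a trace of propionic acid at 140 °C (Johnson orthoester Claisen) moves only a CH2CO2Et group to C6, again suprafacially. This gives the ethyl ester F1. No C8 centre is made, so chair or boat does not matter.
- LiOH gives the acetic acid F2.
- F2 is coupled through its pivaloyl mixed anhydride to lithiated (R)-4-benzyloxazolidin-2-one, giving the imide F3.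
- NaN(SiMe3)2 and MeI methylate the chelated Z enolate on the face away from the benzyl group (Evans alkylation). This gives the methylated imide F4 with 8R under reagent control.
- LiOH/H2O2 then releases 12.

Step 10 (slow ene reaction of a hindered cis-disubstituted alkene). The fallback sets out from 12 and comes back at 19. It brings the C1 oxygen in from the carboxyl group instead of from singlet oxygen.
- I2 and NaHCO3 in MeCN close the cis-fused iodolactone F5, with the lactone oxygen on C1 on the side-chain face and iodine on C2 anti to it.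
- 1,8-Diazabicyclo[5.4.0]undec-7-ene in warm toluene removes the iodide by anti elimination towards C3, giving the unsaturated lactone F6.
- One equivalent of 14 at −78 °C opens the lactone to the hydroxy ketone F7.
- MnO2 oxidises the allylic C1 alcohol of F7 to 19.

Step 5 (the acid-sensitive skipped diene may isomerise, or methanol may be lost with aromatisation). The fallback sets out from 6 and comes back at 8, leaving out 7 and step 6.
- Catalytic Ph3SiOReO3 in Et2O at −50 to 0 °C brings about a redox-neutral 1,3-transposition of the allylic alcohol through the perrhenate ester.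
- The shift is reversible and settles on the trisubstituted alkene and the more stable cis (diequatorial) secondary alcohol 8.
- It makes no compound outside the list (F0).

**Further compounds**
F1 | step 8 | ethyl 2-[(1S,5R)-5-methoxy-1-(prop-2-en-1-yl)cyclohex-2-en-1-yl]acetate | C=CC[C@@]1(CC(=O)OCC)C[C@H](OC)CC=C1
F2 | step 8 | 2-[(1S,5R)-5-methoxy-1-(prop-2-en-1-yl)cyclohex-2-en-1-yl]acetic acid | C=CC[C@@]1(CC(=O)O)C[C@H](OC)CC=C1
F3 | step 8 | (4R)-4-benzyl-3-{2-[(1S,5R)-5-methoxy-1-(prop-2-en-1-yl)cyclohex-2-en-1-yl]acetyl}oxazolidin-2-one | C=CC[C@@]1(CC(=O)N2C(=O)OC[C@H]2Cc2ccccc2)C[C@H](OC)CC=C1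
F4 | step 8 | (4R)-4-benzyl-3-{(2R)-2-[(1R,5R)-5-methoxy-1-(prop-2-en-1-yl)cyclohex-2-en-1-yl]propanoyl}oxazolidin-2-one | C=CC[C@@]1([C@@H](C)C(=O)N2C(=O)OC[C@H]2Cc2ccccc2)C[C@H](OC)CC=C1
F5 | step 10 | cis-fused iodolactone of 12 (lactone O on C1 cis to C8, iodine on C2 trans to it) | C=CC[C@@]12C[C@H](OC)C[C@@H](I)[C@@H]1OC(=O)[C@@H]2C
F6 | step 10 | cis-fused C2=C3 unsaturated lactone | C=CC[C@@]12C[C@H](OC)C=C[C@@H]1OC(=O)[C@@H]2C
F7 | step 10 | C1 allylic alcohol of 19 (OH cis to the side chain) | C=CC[C@@]1([C@@H](C)C(=O)c2ccc(OC)c(OC)c2)C[C@H](OC)C=C[C@@H]1O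
F0 | step 5 | none | none
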